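## Retrosynthesis
- The target is a threo (7S,8S) β‑O‑4 aryl glycerol ether. The last step is removal of two benzyl ethers (Ar–OBn to Ar–OH) from the diol.
- The 1,3‑diol comes from reductive removal of an Evans auxiliary from a syn aldol adduct, which sets C7 and C8 in one step.
- The aldol disconnects to 4‑benzyloxy‑3‑methoxybenzaldehyde and an α‑aryloxyacetyl (R)‑4‑benzyloxazolidinone. That imide comes from the mono‑benzylated 2,6‑dimethoxyhydroquinone and the bromoacetyl imide.
- No rings are formed. Both arenes are used preformed, and the oxazolidinone is a recoverable auxiliary.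

**Assumptions:** 2,6‑dimethoxyhydroquinone (1) and 4‑benzyloxy‑3‑methoxybenzaldehyde (8) are commercially available. The target is (7S,8S), which is threo and syn in the zigzag drawing C9–C8–C7–Ar. An Evans syn aldol with the (R)‑benzyl auxiliary gives this configuration.

## Route

**Step 1**
Reactants: 1 (2,6‑dimethoxybenzene‑1,4‑diol); 2 (benzyl bromide)
Product: 3 (4‑(benzyloxy)‑2,6‑dimethoxyphenol)
Conditions: 2 (0.95 equiv), K2CO3, acetone, N2, rt
Reagents that add atoms: benzyl bromide, BrCc1ccccc1
Why: Williamson etherification is selective for the unhindered 4‑OH, because the 1‑OH is flanked by two OMe groups. This leaves the hindered OH free to become the ether oxygen.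

**Step 2**
Reactants: 4 ((R)‑4‑benzyloxazolidin‑2‑one); 5 (bromoacetyl bromide)
Product: 6 ((R)‑4‑benzyl‑3‑(2‑bromoacetyl)oxazolidin‑2‑one)
Conditions: n‑BuLi, THF, –78 °C; then 5
Reagents that add atoms: bromoacetyl bromide, BrCC(=O)Br
Why: N‑acylation of the lithiated oxazolidinone. The auxiliary stereocentre is untouched and carries the stereochemical information for step 4.

**Step 3**
Reactants: 3; 6
Product: 7 ((R)‑4‑benzyl‑3‑[2‑(4‑benzyloxy‑2,6‑dimethoxyphenoxy)acetyl]oxazolidin‑2‑one)
Conditions: K2CO3, KI (cat.), acetone, 40 °C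
Reagents that add atoms: none (6 is the alkylating agent)
Why: SN2 O‑alkylation of the phenoxide at the reactive α‑bromo carbonyl. No stereocentre is formed.

**Step 4**
Reactants: 7; 8 (4‑benzyloxy‑3‑methoxybenzaldehyde)
Product: 9 ((R)‑4‑benzyl‑3‑[(2R,3S)‑3‑(4‑benzyloxy‑3‑methoxyphenyl)‑3‑hydroxy‑2‑(4‑benzyloxy‑2,6‑dimethoxyphenoxy)propanoyl]oxazolidin‑2‑one)
Conditions: Bu2BOTf, i‑Pr2NEt, CH2Cl2, –78 to 0 °C; then 8; then pH 7 buffer, MeOH, 30% H2O2, 0 °C
Reagents that add atoms: none (8 is the electrophile; boron is removed in the oxidative work‑up)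
Why: This is an Evans boron aldol. The Z‑enolate reacts through a Zimmerman–Traxler chair with the auxiliary dipole opposed, giving the syn aldol. The (R)‑benzyl auxiliary fixes the absolute sense, so C8 is R and C7 is S (these descriptors become S,S after step 5).

**Step 5**
Reactants: 9
Product: 10 ((1S,2S)‑1‑(4‑benzyloxy‑3‑methoxyphenyl)‑2‑(4‑benzyloxy‑2,6‑dimethoxyphenoxy)propane‑1,3‑diol) plus recovered 4
Conditions: LiBH4, THF, MeOH (2 equiv), 0 °C
Reagents that add atoms: none
Why: Hydride reduction of the acyl imide to the primary alcohol releases the auxiliary. The benzyl ethers and aryl ethers are inert, and the low temperature avoids epimerisation at C8.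

**Step 6**
Reactants: 10
Product: 11 (target, (1S,2S)‑1‑(4‑hydroxy‑3‑methoxyphenyl)‑2‑(4‑hydroxy‑2,6‑dimethoxyphenoxy)propane‑1,3‑diol)
Conditions: H2 (1 atm), 10% Pd/C, EtOAc/MeOH, rt, 2–3 h (monitor)
Reagents that add atoms: none
Why: Catalytic hydrogenolysis of both aryl benzyl ethers. The benzylic alcohol and aryl ether C–O bonds survive short reaction times, and no stereocentre is touched.

## Compound list
1 | 2,6‑dimethoxybenzene‑1,4‑diol | COc1cc(O)cc(OC)c1O | starting material
2 | benzyl bromide | BrCc1ccccc1 | starting material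
3 | 4‑(benzyloxy)‑2,6‑dimethoxyphenol | COc1cc(OCc2ccccc2)cc(OC)c1O | intermediate
4 | (R)‑4‑benzyloxazolidin‑2‑one | O=C1N[C@H](Cc2ccccc2)CO1 | starting material
5 | bromoacetyl bromide | BrCC(=O)Br | starting material
6 | (R)‑4‑benzyl‑3‑(2‑bromoacetyl)oxazolidin‑2‑one | O=C1N(C(=O)CBr)[C@H](Cc2ccccc2)CO1 | intermediate
7 | (R)‑4‑benzyl‑3‑[2‑(4‑benzyloxy‑2,6‑dimethoxyphenoxy)acetyl]oxazolidin‑2‑one | O=C1N(C(=O)COc2c(OC)cc(OCc3ccccc3)cc2OC)[C@H](Cc2ccccc2)CO1 | intermediate
8 | 4‑benzyloxy‑3‑methoxybenzaldehyde | COc1cc(C=O)ccc1OCc1ccccc1 | starting material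
9 | Evans syn aldol adduct | COc1cc([C@H](O)[C@H](C(=O)N3C(=O)OC[C@H]3Cc3ccccc3)Oc2c(OC)cc(OCc3ccccc3)cc2OC)ccc1OCc1ccccc1 | intermediate
10 | (1S,2S)‑bis‑O‑benzyl diol | COc1cc([C@H](O)[C@H](CO)Oc2c(OC)cc(OCc3ccccc3)cc2OC)ccc1OCc1ccccc1 | intermediate
11 | (1S,2S)‑1‑(4‑hydroxy‑3‑methoxyphenyl)‑2‑(4‑hydroxy‑2,6‑dimethoxyphenoxy)propane‑1,3‑diol | COc1cc([C@H](O)[C@H](CO)Oc2c(OC)cc(O)cc2OC)ccc1O | target

## Totals
- Total steps: 6.
- Longest linear sequence: 5 (step 2 → 3 → 4 → 5 → 6; step 1 runs in parallel and feeds step 3).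

## Three steps most likely to fail
1. **Step 4 (aldol).** The α‑aryloxy imide and the electron‑rich aldehyde may give poor syn selectivity or conversion. Fallback: run a racemic lithium‑enolate aldol of methyl 2‑(aryloxy)acetate (from 3 and methyl bromoacetate) with 8, reduce to the diol, and separate the threo pair by preparative chiral HPLC.
2. **Step 3 (O‑alkylation).** The hindered phenoxide may attack the imide carbonyl and cleave the auxiliary. Fallback: alkylate 3 with ethyl bromoacetate, saponify, and couple the acid to (R)‑4‑benzyloxazolidinone through the pivaloyl mixed anhydride.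
3. **Step 1 (mono‑benzylation).** Over‑alkylation or oxidation of the hydroquinone could lower the yield. Fallback: protect the unhindered OH selectively as its TBS ether (TBSCl, imidazole), carry it through steps 3–5, and remove it with TBAF together with a hydrogenolysis of the remaining benzyl ethers.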